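**Retrosynthetic overview**

1. Target 22 comes from lactone 18. The (E)-bromomethylidene is built last on the lactone carbonyl by methylenation, twofold bromination–dehydrobromination to =CBr2, and Pd-catalysed removal of the bromine cis to the ring oxygen.
2. Feature used: the oxirane (ring C) spans the two ring B carbons that follow the enol-ether carbon C(=CHBr), namely C(CH3)(O) and CH(O). With that carbon at the lactone level, this is a glycidic ester whose Cα–Cβ bond is a ring B bond.
3. Key disconnection: 18 comes from aldehyde 2,2-dibromopropanoate 16 by a samarium-triggered intramolecular Darzens reaction. The C–C bond closes ring B (oxepanone), then the C–O bond closes ring C.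
4. 16 comes from ring A alcohol 12 (acylation, ozonolysis), 12 from bromo ketone 9 (methylenation, epoxidation, hydride), 9 from enone 4 (cuprate addition–allylation, OH to Br with inversion), and 4 from 2-methylcyclohex-2-en-1-one (CBS reduction, allylic oxidation).
5. Ring order: ring A (cyclohexane) is purchased; rings B and C are closed together in step 13.

Key step: step 13

Remark on the chemistry: ring A = cyclohexane, ring B = oxepane, ring C = oxirane; compounds 1, 5 and 13 are assumed to be purchased.

**Route**

Step 1
Reactants: 1 2-methylcyclohex-2-en-1-one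
Product: 2 (S)-2-methylcyclohex-2-en-1-ol
Conditions: (R)-2-methyl-CBS-oxazaborolidine (10 mol %), BH3·SMe2 (0.6 equiv), THF, −20 °C; MeOH quench
Reagents that add atoms: none
Why: Corey–Bakshi–Shibata reduction, in which the (R)-oxazaborolidine binds the ketone with the methyl-substituted alkenyl side as the large group and delivers hydride 1,2 to one face, which should give the (S)-carbinol that later becomes the C–Br carbon after inversion.

Step 2
Reactants: 2 (S)-2-methylcyclohex-2-en-1-ol
Product: 3 (S)-tert-butyldimethyl[(2-methylcyclohex-2-en-1-yl)oxy]silane
Conditions: TBSCl, imidazole, DMF, rt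
Reagents that add atoms: tert-butyldimethylsilyl chloride, CC(C)(C)[Si](C)(C)Cl
Why: Imidazole-promoted silylation masks the alcohol for the oxidation and the cuprate step without touching the stereocentre.

Step 3
Reactants: 3 (S)-tert-butyldimethyl[(2-methylcyclohex-2-en-1-yl)oxy]silane
Product: 4 (S)-4-[(tert-butyldimethylsilyl)oxy]-3-methylcyclohex-2-en-1-one
Conditions: Rh2(cap)4 (dirhodium tetrakis(caprolactamate), 1 mol %), t-BuOOH (70 % aq., 5 equiv), K2CO3 (0.5 equiv), CH2Cl2, rt
Reagents that add atoms: tert-butyl hydroperoxide, CC(C)(C)OO
Why: Peroxyl-radical allylic C–H oxidation should convert the ring CH2 next to the unsubstituted alkene carbon into the conjugated ketone, because the C–H on the silyloxy carbon is shielded and, with the silyloxy group pseudoaxial to avoid the vinylic methyl, poorly aligned with the π bond; the stereocentre is not involved.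

Step 4
Reactants: 4 (S)-4-[(tert-butyldimethylsilyl)oxy]-3-methylcyclohex-2-en-1-one; 5 allyl bromide
Product: 7 (2R,4S)-2-allyl-4-[(tert-butyldimethylsilyl)oxy]-3,3-dimethylcyclohexan-1-one, via lithium enolate 6 (not isolated)
Conditions: CuI, MeLi (2 equiv), Et2O, 0 °C; then 4, −20 → 0 °C; then 5, HMPA, THF, −30 °C → rt
Reagents that add atoms: lithium dimethylcuprate, [Li+].C[Cu-]C
Why: Conjugate addition of the Gilman cuprate creates the gem-dimethyl carbon and the regiodefined enolate 6, whose allylation should occur anti to the silyloxy group (2,4-trans, C2 = R), because chair-like axial attack on the half-chair with equatorial OTBS avoids a syn-diaxial contact while the pseudoaxial methyl of the new quaternary carbon blocks the other face.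

Step 5
Reactants: 7 (2R,4S)-2-allyl-4-[(tert-butyldimethylsilyl)oxy]-3,3-dimethylcyclohexan-1-one
Product: 8 (2R,4S)-2-allyl-4-hydroxy-3,3-dimethylcyclohexan-1-one
Conditions: HF (48 % aq.), MeCN, 0 °C → rt
Reagents that add atoms: none
Why: Acidic fluoride desilylation frees the secondary alcohol under non-basic conditions, so the ketone α-stereocentre set under kinetic control is not epimerised.

Step 6
Reactants: 8 (2R,4S)-2-allyl-4-hydroxy-3,3-dimethylcyclohexan-1-one
Product: 9 (2R,4R)-2-allyl-4-bromo-3,3-dimethylcyclohexan-1-one
Conditions: CBr4 (3 equiv), PPh3 (3 equiv), 2,6-lutidine, toluene, 0 → 60 °C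
Reagents that add atoms: carbon tetrabromide, BrC(Br)(Br)Br
Why: Appel reaction, in which the alkoxyphosphonium group (axial in the chair with equatorial allyl) is displaced by bromide from the equatorial side in an SN2 step with inversion, which should give the equatorial (4R) bromide cis to the allyl group.

Step 7
Reactants: 9 (2R,4R)-2-allyl-4-bromo-3,3-dimethylcyclohexan-1-one
Product: 10 (1R,3S)-1-bromo-2,2-dimethyl-4-methylidene-3-(prop-2-en-1-yl)cyclohexane
Conditions: Cp2TiMe2 (2.5 equiv), toluene, 65 °C, dark
Reagents that add atoms: dimethyltitanocene, [CH3-].[CH3-].[Ti+4].c1cc[cH-]c1.c1cc[cH-]c1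
Why: Petasis methylenation with the non-basic titanium methylidene converts the hindered ketone into the exocyclic alkene without epimerising the α-centre or eliminating the bromide.

Step 8
Reactants: 10 (1R,3S)-1-bromo-2,2-dimethyl-4-methylidene-3-(prop-2-en-1-yl)cyclohexane
Product: 11 (3R,4R,6R)-6-bromo-5,5-dimethyl-4-(prop-2-en-1-yl)-1-oxaspiro[2.5]octane
Conditions: mCPBA (1.05 equiv), NaHCO3, CH2Cl2, −10 → 0 °C
Reagents that add atoms: 3-chloroperoxybenzoic acid, OOC(=O)c1cccc(Cl)c1
Why: Prilezhaev epoxidation should select the more nucleophilic 1,1-disubstituted alkene over the monosubstituted allyl alkene and, on the chair fixed by equatorial allyl and bromine, attack from the equatorial side away from the axial methyl of the gem-dimethyl carbon, placing the oxygen equatorial (trans to allyl) and the CH2 axial.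

Step 9
Reactants: 11 (3R,4R,6R)-6-bromo-5,5-dimethyl-4-(prop-2-en-1-yl)-1-oxaspiro[2.5]octane
Product: 12 (1R,2R,4R)-4-bromo-1,3,3-trimethyl-2-(prop-2-en-1-yl)cyclohexan-1-ol
Conditions: LiAlH4, Et2O, 0 °C → rt
Reagents that add atoms: none
Why: Hydride opens the spiro-oxirane by SN2 attack at its CH2 carbon, which becomes the axial methyl and leaves the equatorial tertiary alcohol, while the equatorial secondary bromide next to a quaternary carbon should resist displacement at this temperature.

Step 10
Reactants: 13 2,2-dibromopropanoic acid
Product: 14 2,2-dibromopropanoyl chloride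
Conditions: (COCl)2, DMF (cat.), CH2Cl2, 0 °C → rt; used crude
Reagents that add atoms: oxalyl chloride, ClC(=O)C(Cl)=O
Why: Acid chloride formation through the Vilsmeier-type chloroiminium species is standard for an acid without α-hydrogen.

Step 11
Reactants: 12 (1R,2R,4R)-4-bromo-1,3,3-trimethyl-2-(prop-2-en-1-yl)cyclohexan-1-ol; 14 2,2-dibromopropanoyl chloride
Product: 15 (1R,2R,4R)-4-bromo-1,3,3-trimethyl-2-(prop-2-en-1-yl)cyclohexyl 2,2-dibromopropanoate
Conditions: 14 (2 equiv), pyridine, DMAP (0.2 equiv), CH2Cl2, 0 °C → rt
Reagents that add atoms: none
Why: DMAP-catalysed acylation (nucleophilic catalysis) of the tertiary alcohol should succeed because the acid chloride is activated by two α-bromines and cannot form a ketene.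

Step 12
Reactants: 15 (1R,2R,4R)-4-bromo-1,3,3-trimethyl-2-(prop-2-en-1-yl)cyclohexyl 2,2-dibromopropanoate
Product: 16 (1R,2R,4R)-4-bromo-1,3,3-trimethyl-2-(2-oxoethyl)cyclohexyl 2,2-dibromopropanoate
Conditions: O3, CH2Cl2, −78 °C; then Me2S, −78 °C → rt
Reagents that add atoms: ozone, [O-][O+]=O
Why: Ozonolysis of the only alkene with reductive work-up gives the aldehyde, and Me2S is chosen because a phosphine would debrominate the geminal dibromide.

Step 13
Reactants: 16 (1R,2R,4R)-4-bromo-1,3,3-trimethyl-2-(2-oxoethyl)cyclohexyl 2,2-dibromopropanoate
Product: 18 tricyclic epoxy lactone, via samarium bromo aldolate 17 (not isolated)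
Conditions: SmI2 (0.1 M in THF, 2.0–2.1 equiv, added over 1 h to the end point), THF (0.005 M in 16), −78 °C; then HMPA (8 equiv), −78 °C → rt
Reagents that add atoms: none
Why: Two single-electron transfers from divalent samarium to the geminal dibromide (the secondary ring bromide and the aldehyde should survive in THF at −78 °C without a donor additive) give a trivalent-samarium bromo enolate without any base, so the enolisable aldehyde is not deprotonated; this is a Reformatsky-triggered Darzens glycidic ester condensation, run intramolecularly. The enolate carbon adds to the tethered aldehyde in a 7-(enolendo)-exo-trig aldol that forms the C(CH3)–CH bond and closes ring B as aldolate 17, helped by the diequatorial (gauche) placement of the ester oxygen and the oxoethyl arm on the ring A chair and by free rotation about the C–O bond of the ketene-acetal-type enolate. The alkoxide then displaces the tertiary α-bromide in a 3-exo-tet closure with inversion that forms the C–O bond of ring C; HMPA is added only after the divalent samarium is spent, to raise the nucleophilicity of the alkoxide and to mask the Lewis-acidic samarium halides that could reopen the glycidic lactone. The relative configuration of the two new stereocentres is fixed by the mechanism, since only an aldolate with oxygen and bromine on opposite faces can close, and aldolates that cannot close should revert by retro-aldol and re-enter. The absolute sense (oxirane oxygen on the face of the ring-fusion hydrogen, opposite the angular methyl) should follow from the chair of the trans-fused ring B, in which the C–O bond on that face and the C–Br bond on the methyl face are antiperiplanar, whereas the other closable aldolate has both bonds equatorial and must pass through a twist-boat with its oxygen under the angular methyl. The step therefore needs reduction of the activated C–Br bonds only, no more than two equivalents of SmI2 (an excess would eliminate the aldolate to the unsaturated lactone), and high dilution against intermolecular aldol.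

Step 14
Reactants: 18 tricyclic epoxy lactone
Product: 19 methylidene enol ether
Conditions: Cp2TiMe2 (3 equiv), toluene, 70 °C, dark; filtration through basic alumina
Reagents that add atoms: dimethyltitanocene, [CH3-].[CH3-].[Ti+4].c1cc[cH-]c1.c1cc[cH-]c1
Why: Petasis methylenation of the lactone carbonyl under neutral conditions should spare the oxirane and the bromide, and the exocyclic enol ether cannot migrate into the ring because the neighbouring carbon is quaternary.

Step 15
Reactants: 19 methylidene enol ether
Product: 21 dibromomethylidene enol ether, via bromomethylidene enol ether 20 (not isolated)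
Conditions: Br2 (1.05 equiv), CH2Cl2, −78 °C, then i-Pr2NEt (1.2 equiv), −78 → 0 °C; then the same cycle again (Br2 1.1 equiv, i-Pr2NEt 1.5 equiv)
Reagents that add atoms: bromine, BrBr
Why: Electrophilic bromination of the enol ether and amine-induced loss of HBr from the α-bromo ether (the only β-hydrogens are on the exocyclic carbon), carried out twice, converge on the =CBr2 compound whatever the geometry of 20, which is expected to form mainly with bromine cis to the ring oxygen, that is, with the wrong geometry for the target.

Step 16
Reactants: 21 dibromomethylidene enol ether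
Product: 22 target CNP0375295.2
Conditions: Pd(PPh3)4 (5 mol %), Bu3SnH (1.05 equiv), toluene, rt, dark
Reagents that add atoms: none
Why: Palladium-catalysed hydrodebromination of a 1,1-dibromoalkene with tin hydride, in which zerovalent palladium should insert into the less hindered C–Br bond (cis to the ring oxygen, remote from the quaternary oxirane carbon) and hydride transfer with reductive elimination retains geometry, leaving the bromine cis to the oxirane carbon as the (E) enol ether requires.

**Compound list**

1 | 2-methylcyclohex-2-en-1-one | CC1=CCCCC1=O | starting material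
2 | (S)-2-methylcyclohex-2-en-1-ol | CC1=CCCC[C@@H]1O | intermediate
3 | (S)-tert-butyldimethyl[(2-methylcyclohex-2-en-1-yl)oxy]silane | CC1=CCCC[C@@H]1O[Si](C)(C)C(C)(C)C | intermediate
4 | (S)-4-[(tert-butyldimethylsilyl)oxy]-3-methylcyclohex-2-en-1-one | CC1=CC(=O)CC[C@@H]1O[Si](C)(C)C(C)(C)C | intermediate
5 | allyl bromide (3-bromoprop-1-ene) | C=CCBr | starting material
6 | lithium (S)-4-[(tert-butyldimethylsilyl)oxy]-3,3-dimethylcyclohex-1-en-1-olate | CC1(C)C=C(O[Li])CC[C@@H]1O[Si](C)(C)C(C)(C)C | intermediate (not isolated)
7 | (2R,4S)-2-allyl-4-[(tert-butyldimethylsilyl)oxy]-3,3-dimethylcyclohexan-1-one (allyl and silyloxy trans) | CC1(C)[C@@H](O[Si](C)(C)C(C)(C)C)CCC(=O)[C@@H]1CC=C | intermediate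
8 | (2R,4S)-2-allyl-4-hydroxy-3,3-dimethylcyclohexan-1-one | CC1(C)[C@@H](O)CCC(=O)[C@@H]1CC=C | intermediate
9 | (2R,4R)-2-allyl-4-bromo-3,3-dimethylcyclohexan-1-one (allyl and Br cis, both equatorial) | CC1(C)[C@H](Br)CCC(=O)[C@@H]1CC=C | intermediate
10 | (1R,3S)-1-bromo-2,2-dimethyl-4-methylidene-3-(prop-2-en-1-yl)cyclohexane | CC1(C)[C@H](Br)CCC(=C)[C@@H]1CC=C | intermediate
11 | (3R,4R,6R)-6-bromo-5,5-dimethyl-4-(prop-2-en-1-yl)-1-oxaspiro[2.5]octane (oxirane O equatorial, trans to allyl) | CC1(C)[C@H](Br)CC[C@@]2(OC2)[C@@H]1CC=C | intermediate
12 | (1R,2R,4R)-4-bromo-1,3,3-trimethyl-2-(prop-2-en-1-yl)cyclohexan-1-ol (OH, allyl and Br equatorial; C1 methyl axial) | CC1(C)[C@H](Br)CC[C@@](C)(O)[C@@H]1CC=C | intermediate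
13 | 2,2-dibromopropanoic acid | CC(Br)(Br)C(O)=O | starting material
14 | 2,2-dibromopropanoyl chloride | CC(Br)(Br)C(Cl)=O | intermediate
15 | (1R,2R,4R)-4-bromo-1,3,3-trimethyl-2-(prop-2-en-1-yl)cyclohexyl 2,2-dibromopropanoate | CC1(C)[C@H](Br)CC[C@@](C)(OC(=O)C(C)(Br)Br)[C@@H]1CC=C | intermediate
16 | (1R,2R,4R)-4-bromo-1,3,3-trimethyl-2-(2-oxoethyl)cyclohexyl 2,2-dibromopropanoate (key-step precursor) | CC1(C)[C@H](Br)CC[C@@](C)(OC(=O)C(C)(Br)Br)[C@@H]1CC=O | intermediate
17 | diiodosamarium alkoxide of the trans-fused ring A/ring B bromo aldol lactone (oxepan-2-one; C3 carries CH3 and Br, Br on the face of the angular methyl; C4–O on the face of the ring-fusion H) | CC1(C)[C@H](Br)CC[C@@]2(C)OC(=O)[C@](C)(Br)[C@@H](O[Sm](I)I)C[C@H]12 | intermediate (not isolated)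
18 | tricyclic epoxy lactone: ring A (equatorial Br, gem-dimethyl) trans-fused to oxepan-2-one ring B, with oxirane ring C across C3(CH3)–C4, oxirane O on the face of the ring-fusion H and opposite the angular methyl | CC1(C)[C@H](Br)CC[C@@]2(C)OC(=O)[C@@]3(C)O[C@H]3C[C@H]12 | intermediate
19 | methylidene enol ether (C=O of 18 replaced by C=CH2) | CC1(C)[C@H](Br)CC[C@@]2(C)OC(=C)[C@@]3(C)O[C@H]3C[C@H]12 | intermediate
20 | bromomethylidene enol ether, mixture of double-bond isomers | CC1(C)[C@H](Br)CC[C@@]2(C)OC(=CBr)[C@@]3(C)O[C@H]3C[C@H]12 | intermediate (not isolated)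
21 | dibromomethylidene enol ether | CC1(C)[C@H](Br)CC[C@@]2(C)OC(=C(Br)Br)[C@@]3(C)O[C@H]3C[C@H]12 | intermediate
22 | CNP0375295.2, the (E)-bromomethylidene enol ether (vinylic Br trans to the ring oxygen) | CC1(C)[C@H](Br)CC[C@@]2(C)O/C(=C/Br)[C@@]3(C)O[C@H]3C[C@H]12 | target

**Step count and risks**

Total step count: 16. Longest linear sequence: 15 steps (steps 1–9 and 11–16; step 10 prepares the acid chloride on the side).

Steps most likely to fail:

- **Step 13.** Closure of ring C may lag behind the aldol, so that the bromo aldolate is reduced on to the unsaturated lactone or reopened. The retro-aldol funnel may also deliver the oxirane on the methyl face, because the closing conformer carries a transannular Br/CH3 contact, and intermolecular aldol may compete. Fallback: from 16, an excess of SmI2 (about 4.5 equiv, THF, −78 °C → rt) is used deliberately, so that aldolate 17 undergoes reductive elimination to the α-methyl α,β-unsaturated ε-lactone F1. Epoxidation of F1 with dimethyldioxirane (acetone, 0 °C → rt) should then occur on the face opposite the angular methyl and rejoins the route at 18.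

- **Step 6.** E2 elimination across the antiperiplanar axial hydrogen, or 1,2-methyl migration from the neopentyl centre, may outrun substitution, and the α-centre may epimerise if HBr builds up. Fallback: from 8, the alcohol is converted into the triflate F2 (Tf2O, 2,6-di-tert-butylpyridine, CH2Cl2, −78 °C). This is displaced at low temperature by a soluble bromide (Bu4NBr, toluene, −40 → 0 °C), so that a pre-formed sulfonate leaving group and a salt nucleophile replace the phosphonium chemistry; the route is rejoined at 9.

- **Step 15.** The bromo oxocarbenium ion or liberated HBr may open the neighbouring oxirane, or adventitious water may hydrolyse the enol ether. Fallback: from 18, without passing through 19, the lactone carbonyl is olefinated directly with the dibromomethylene ylide (CBr4, PPh3, Zn dust, THF, reflux; Ramirez/Corey–Fuchs-type olefination of a lactone), which rejoins the route at 21. This fallback forms no compound outside the list (F0).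

**Further compounds**

F1 | step 13 | α-methyl α,β-unsaturated ε-lactone (ring A trans-fused to 3-methyl-oxepin-2-one with a C3=C4 double bond) | CC1(C)[C@H](Br)CC[C@@]2(C)OC(=O)C(C)=CC[C@H]12
F2 | step 6 | (1S,3R)-3-allyl-2,2-dimethyl-4-oxocyclohexyl trifluoromethanesulfonate | CC1(C)[C@@H](OS(=O)(=O)C(F)(F)F)CCC(=O)[C@@H]1CC=C
F0 | step 15 | none | none
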